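**Strategy.** The route rests on cutting ring A between its two adjacent ring C anchors: O1 on C8a and the C4 carbonyl on C4a, which sit side by side between the C8 prenyl group and the C5 oxygen. That ortho oxygen/acyl pair is traced back to an aryne (C4a≡C8a) and a carboxylate. In one operation, fluoride releases the aryne from a fully substituted ortho-silylaryl triflate (prenyl, OMe and OMOM in place), the carboxylate oxygen adds at C8a and the acyl group shifts to C4a. The acid partner already holds ring B and the C2 oxygen stereocentre as a (3R)-silyl ether; a later inverting closure of O1–C2 gives the (2S)-flavanone.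

Key step: step 15

**Remarks.**
- Flavanone numbering (O1, C2–C8a, primes for ring B) is used for positions, also in open-chain precursors.
- Configuration was checked along the whole route: (3R) in the acid and in the open-chain ketone, inverted to (2S) on ring closure, which matches the target.
- The acid enters the key step as its pre-formed, dried cesium salt, so that no acidic proton or bifluoride is present. The C2 oxygen is kept as a TBS ether, which is a poor leaving group and is removable with buffered fluoride.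
- Assumption: 5-methoxyresorcinol, resorcinol, prenyl bromide, 3-methylbut-2-enal and ethyl acetate are bought.

**Ring A fragment**

Step 1
Reactants: 1 5-methoxyresorcinol
Product: 2 3-methoxy-5-(methoxymethoxy)phenol
Conditions: NaH (1.0 equiv), DMF, 0 °C; MOMCl (1.0 equiv), 0 °C to rt
Reagents that add atoms: chloromethyl methyl ether (MOMCl), COCCl
Why: Williamson-type O-alkylation of one of two equivalent phenols, so one equivalent of base and MOMCl should give mainly the mono-ether in a statistical mixture from which diol 1 and the bis-ether are separated and recycled.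

Step 2
Reactants: 2 3-methoxy-5-(methoxymethoxy)phenol
Product: 3 3-methoxy-5-(methoxymethoxy)phenyl N,N-diethylcarbamate
Conditions: Et2NCOCl, K2CO3, MeCN, reflux
Reagents that add atoms: N,N-diethylcarbamoyl chloride, CCN(CC)C(=O)Cl
Why: Nucleophilic acyl substitution by the phenoxide installs the O-aryl carbamate, the strongest oxygen-based directing group for the two lithiations that follow, while the MOM and methyl ethers are inert to carbonate.

Step 3
Reactants: 3 3-methoxy-5-(methoxymethoxy)phenyl N,N-diethylcarbamate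
Product: 5 5-methoxy-3-(methoxymethoxy)-2-(trimethylsilyl)phenyl N,N-diethylcarbamate, via aryllithium 4 (not isolated)
Conditions: s-BuLi (1.1 equiv), TMEDA, THF, −78 °C; TMSCl, −78 °C to rt
Reagents that add atoms: chlorotrimethylsilane, C[Si](C)(C)Cl
Why: Directed ortho-metalation should be fastest at the position between the carbamate and the chelating OMOM group (the site between carbamate and OMe is the weaker competitor), and silylation at −78 °C outruns the anionic Fries shift of the carbamate; the silyl group marks the future C4a.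

Step 4
Reactants: 5 5-methoxy-3-(methoxymethoxy)-2-(trimethylsilyl)phenyl N,N-diethylcarbamate; 6 prenyl bromide (1-bromo-3-methylbut-2-ene)
Product: 9 3-methoxy-5-(methoxymethoxy)-2-(3-methylbut-2-enyl)-6-(trimethylsilyl)phenyl N,N-diethylcarbamate, via aryllithium 7 (not isolated), via arylcopper 8 (not isolated)
Conditions: s-BuLi (1.2 equiv), TMEDA, THF, −78 °C; CuBr·SMe2 (1.2 equiv), −78 °C; 6, −78 to −20 °C
Reagents that add atoms: none
Why: A second directed ortho-metalation takes the only position still flanked by the carbamate (between it and OMe, the future C8), and the derived arylcopper is allylated by prenyl bromide at its primary carbon (SN2), the low temperature again suppressing the anionic Fries rearrangement.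

Step 5
Reactants: 9 3-methoxy-5-(methoxymethoxy)-2-(3-methylbut-2-enyl)-6-(trimethylsilyl)phenyl N,N-diethylcarbamate
Product: 10 3-methoxy-5-(methoxymethoxy)-2-(3-methylbut-2-enyl)-6-(trimethylsilyl)phenol
Conditions: LiAlH4 (2 equiv), THF, 0 °C to reflux; aqueous potassium sodium tartrate work-up
Reagents that add atoms: none
Why: Hydride reduction of the carbamate carbonyl (reductive cleavage) frees the doubly flanked phenol, which resists hydrolysis, without touching the aryl–silicon bond, the MOM ether or the alkene; the phenol is worked up near neutral pH and used at once because the electron-rich aryl silane is prone to protodesilylation.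

Step 6
Reactants: 10 3-methoxy-5-(methoxymethoxy)-2-(3-methylbut-2-enyl)-6-(trimethylsilyl)phenol
Product: 11 3-methoxy-5-(methoxymethoxy)-2-(3-methylbut-2-enyl)-6-(trimethylsilyl)phenyl trifluoromethanesulfonate
Conditions: KN(SiMe3)2, THF, −78 °C; PhNTf2, −78 °C to rt
Reagents that add atoms: N-phenylbis(trifluoromethanesulfonimide), O=S(=O)(N(c1ccccc1)S(=O)(=O)C(F)(F)F)C(F)(F)F
Why: O-sulfonylation of the potassium phenoxide with a mild triflyl donor gives the ortho-silylaryl triflate under non-acidic conditions that spare the silyl group, the MOM ether and the prenyl alkene.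

**Ring B fragment**

Step 7
Reactants: 12 resorcinol; 13 3-methylbut-2-enal
Product: 15 2,2-dimethyl-2H-chromen-7-ol, via ortho-quinone methide 14 (not isolated)
Conditions: ethylenediammonium diacetate (10 mol %), toluene, reflux, Dean–Stark; 12 in excess
Reagents that add atoms: none
Why: Amine-catalysed Knoevenagel-type condensation of the enal at C4 of resorcinol (para to one hydroxyl, the usual site of electrophilic attack) gives the ortho-quinone methide, whose 6π oxa-electrocyclisation closes the 2H-pyran and so fixes the linear chromene pattern of ring B, while excess resorcinol limits a second annulation.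

Step 8
Reactants: 15 2,2-dimethyl-2H-chromen-7-ol
Product: 16 7-hydroxy-2,2-dimethyl-2H-chromene-6-carbaldehyde
Conditions: MgCl2, Et3N, (CH2O)n, MeCN, reflux
Reagents that add atoms: formaldehyde (as paraformaldehyde), C=O
Why: Casnati–Skattebøl ortho-formylation, in which the magnesium-bound phenoxide delivers formaldehyde to an ortho carbon and a second formaldehyde accepts hydride; of the two ortho positions C6 should be preferred over C8, which is wedged between the two oxygens.

Step 9
Reactants: 16 7-hydroxy-2,2-dimethyl-2H-chromene-6-carbaldehyde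
Product: 17 7-(methoxymethoxy)-2,2-dimethyl-2H-chromene-6-carbaldehyde
Conditions: MOMCl, K2CO3, acetone, reflux
Reagents that add atoms: chloromethyl methyl ether (MOMCl), COCCl
Why: Williamson-type O-alkylation of the chelated salicylaldehyde hydroxyl masks the future C2′ phenol so that no acidic proton interferes with the enolate, hydride and aryne steps.

Step 10
Reactants: 17 7-(methoxymethoxy)-2,2-dimethyl-2H-chromene-6-carbaldehyde; 18 ethyl acetate
Product: 20 ethyl 3-hydroxy-3-[7-(methoxymethoxy)-2,2-dimethyl-2H-chromen-6-yl]propanoate (racemic), via lithium enolate 19 (not isolated)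
Conditions: LiN(iPr)2, 18, THF, −78 °C; 17, −78 °C; aqueous NH4Cl
Reagents that add atoms: none
Why: Aldol addition of the lithium ester enolate to the non-enolisable aryl aldehyde supplies C3 and C4; the carbinol centre is formed racemic on purpose and is erased in the next step.

Step 11
Reactants: 20 ethyl 3-hydroxy-3-[7-(methoxymethoxy)-2,2-dimethyl-2H-chromen-6-yl]propanoate
Product: 21 ethyl 3-[7-(methoxymethoxy)-2,2-dimethyl-2H-chromen-6-yl]-3-oxopropanoate
Conditions: Dess–Martin periodinane (1.2 equiv), pyridine, CH2Cl2, 0 °C to rt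
Reagents that add atoms: none
Why: Dess–Martin oxidation of the benzylic secondary alcohol gives the β-keto ester under buffered, non-aqueous conditions that leave the chromene alkene and the MOM ether alone, a small excess of oxidant avoiding attack at the activated methylene.

Step 12
Reactants: 21 ethyl 3-[7-(methoxymethoxy)-2,2-dimethyl-2H-chromen-6-yl]-3-oxopropanoate
Product: 22 ethyl (3R)-3-hydroxy-3-[7-(methoxymethoxy)-2,2-dimethyl-2H-chromen-6-yl]propanoate
Conditions: RuCl[(R,R)-TsDPEN](p-cymene) (1 mol %), HCO2H/Et3N (1:1), DMF, 40 °C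
Reagents that add atoms: none
Why: Noyori–Ikariya asymmetric transfer hydrogenation, in which the Ru–H/N–H pair of the (R,R)-complex delivers hydride through an outer-sphere six-membered transition state to the ketone face that keeps the aryl ring against the η6-arene, which for aryl ketones with a CH2 arm should give the (R)-carbinol, and neither the chromene alkene nor the ester is reduced.

Step 13
Reactants: 22 ethyl (3R)-3-hydroxy-3-[7-(methoxymethoxy)-2,2-dimethyl-2H-chromen-6-yl]propanoate
Product: 23 ethyl (3R)-3-(tert-butyldimethylsilyloxy)-3-[7-(methoxymethoxy)-2,2-dimethyl-2H-chromen-6-yl]propanoate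
Conditions: TBSCl, imidazole, DMF, rt
Reagents that add atoms: tert-butyldimethylsilyl chloride, CC(C)(C)[Si](C)(C)Cl
Why: Imidazole-promoted silylation of the secondary benzylic alcohol gives an ether that tolerates hydroxide and dry fluoride salts, is a poor leaving group, and leaves the stereocentre untouched.

Step 14
Reactants: 23 ethyl (3R)-3-(tert-butyldimethylsilyloxy)-3-[7-(methoxymethoxy)-2,2-dimethyl-2H-chromen-6-yl]propanoate
Product: 24 (3R)-3-(tert-butyldimethylsilyloxy)-3-[7-(methoxymethoxy)-2,2-dimethyl-2H-chromen-6-yl]propanoic acid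
Conditions: LiOH·H2O, THF/MeOH/H2O, 0 °C to rt; cold 0.5 M HCl to pH 4–5
Reagents that add atoms: lithium hydroxide, [Li+].[OH-]
Why: Saponification at room temperature followed by brief mild acidification gives the acid without β-elimination of the silyloxy group or loss of the MOM ether, and C3 stays (R).

**Union and end game**

Step 15
Reactants: 24 (3R)-3-(tert-butyldimethylsilyloxy)-3-[7-(methoxymethoxy)-2,2-dimethyl-2H-chromen-6-yl]propanoic acid; 11 3-methoxy-5-(methoxymethoxy)-2-(3-methylbut-2-enyl)-6-(trimethylsilyl)phenyl trifluoromethanesulfonate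
Product: 28 (3R)-3-(tert-butyldimethylsilyloxy)-1-[2-hydroxy-4-methoxy-6-(methoxymethoxy)-3-(3-methylbut-2-enyl)phenyl]-3-[7-(methoxymethoxy)-2,2-dimethyl-2H-chromen-6-yl]propan-1-one, via cesium carboxylate 25 (not isolated), via aryne 26 (not isolated), via aryl anion 27 (not isolated)
Conditions: 24, Cs2CO3 (0.5 equiv), MeOH, rt, then evaporation and drying (toluene azeotrope); 11 (1.4 equiv), CsF (4 equiv), 18-crown-6 (0.3 equiv), THF, sealed tube, 65 °C then 100 °C; aqueous NH4Cl
Reagents that add atoms: none
Why: Fluoride removes the trimethylsilyl group of 11 and triflate leaves to give aryne 26 (C4a≡C8a); the carboxylate oxygen of 25 adds at C8a, and the C4a carbanion of 27 attacks its own ester carbonyl through a four-membered transition state, ending at the ortho-acyl phenoxide, so that C8a–O and C4a–C4 form in one operation. The closest known reaction type is the fluoride-mediated insertion of arynes into the C–O bond of carboxylic acids to give ortho-hydroxyaryl ketones, an anionic Fries-type 1,3 O-to-C acyl shift. No ring is closed and no stereocentre is created; the C2 carbinol centre is not part of any reacting centre and is carried through as its TBS ether. Regioselectivity is needed (oxygen at C8a, acyl at C4a): the inductively withdrawing C5–OMOM group distorts the aryne so that the nucleophile attacks the distal carbon C8a and the charge develops at C4a next to oxygen, which should outweigh the steric shielding of C8a by the prenyl group. Chemoselectivity for acyl transfer over protonation of 27, which would stop at the aryl ester, is secured by the pre-formed dry cesium salt in THF, which also protects the silyl and MOM ethers from bifluoride.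

Step 16
Reactants: 28 (3R)-3-(tert-butyldimethylsilyloxy)-1-[2-hydroxy-4-methoxy-6-(methoxymethoxy)-3-(3-methylbut-2-enyl)phenyl]-3-[7-(methoxymethoxy)-2,2-dimethyl-2H-chromen-6-yl]propan-1-one
Product: 29 (3R)-3-hydroxy-1-[2-hydroxy-4-methoxy-6-(methoxymethoxy)-3-(3-methylbut-2-enyl)phenyl]-3-[7-(methoxymethoxy)-2,2-dimethyl-2H-chromen-6-yl]propan-1-one
Conditions: Bu4NF (1.5 equiv), AcOH (1.5 equiv), THF, 0 °C to rt
Reagents that add atoms: none
Why: Fluoride-mediated desilylation buffered with acetic acid frees the benzylic alcohol in a non-basic medium, so that the β-hydroxy ketone should neither dehydrate nor undergo retro-aldol cleavage, while both MOM ethers (the C5 one is needed to leave a single phenol for ring closure) stay on.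

Step 17
Reactants: 29 (3R)-3-hydroxy-1-[2-hydroxy-4-methoxy-6-(methoxymethoxy)-3-(3-methylbut-2-enyl)phenyl]-3-[7-(methoxymethoxy)-2,2-dimethyl-2H-chromen-6-yl]propan-1-one
Product: 31 (2S)-7-methoxy-5-(methoxymethoxy)-2-[7-(methoxymethoxy)-2,2-dimethyl-2H-chromen-6-yl]-8-(3-methylbut-2-enyl)-2,3-dihydro-4H-chromen-4-one, via alkoxyphosphonium ion 30 (not isolated)
Conditions: PPh3, DIAD, toluene, −20 to 0 °C
Reagents that add atoms: none
Why: Intramolecular Mitsunobu etherification, in which the benzylic alcohol is activated as its alkoxyphosphonium ion and displaced by the neighbouring chelated phenoxide in a 6-exo-tet SN2 closure with inversion, turning the (R)-carbinol into (2S)-C2, low temperature and a non-polar solvent disfavouring ionisation of the electron-rich benzylic centre.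

Step 18
Reactants: 31 (2S)-7-methoxy-5-(methoxymethoxy)-2-[7-(methoxymethoxy)-2,2-dimethyl-2H-chromen-6-yl]-8-(3-methylbut-2-enyl)-2,3-dihydro-4H-chromen-4-one
Product: 32 maackiaflavanone A, (2S)-5-hydroxy-2-(7-hydroxy-2,2-dimethyl-2H-chromen-6-yl)-7-methoxy-8-(3-methylbut-2-enyl)-2,3-dihydro-4H-chromen-4-one
Conditions: 3 M aqueous HCl/MeOH (1:10), 40 °C
Reagents that add atoms: none
Why: Acid-catalysed acetal cleavage (transacetalisation to dimethoxymethane) removes both MOM ethers, the C5 one assisted by the peri carbonyl; O1 is a vinylogous ester oxygen too weakly basic to ionise C2, the chromene is inert, and the C8 prenyl group has no free ortho hydroxyl to cyclise onto.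

**Compound list**

1 | 5-methoxyresorcinol | COc1cc(O)cc(O)c1 | starting material
2 | 3-methoxy-5-(methoxymethoxy)phenol | COCOc1cc(O)cc(OC)c1 | intermediate
3 | 3-methoxy-5-(methoxymethoxy)phenyl N,N-diethylcarbamate | CCN(CC)C(=O)Oc1cc(OC)cc(OCOC)c1 | intermediate
4 | 2-(diethylcarbamoyloxy)-4-methoxy-6-(methoxymethoxy)phenyllithium | CCN(CC)C(=O)Oc1cc(OC)cc(OCOC)c1[Li] | intermediate (not isolated)
5 | 5-methoxy-3-(methoxymethoxy)-2-(trimethylsilyl)phenyl N,N-diethylcarbamate | CCN(CC)C(=O)Oc1cc(OC)cc(OCOC)c1[Si](C)(C)C | intermediate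
6 | prenyl bromide (1-bromo-3-methylbut-2-ene) | CC(C)=CCBr | starting material
7 | 2-(diethylcarbamoyloxy)-6-methoxy-4-(methoxymethoxy)-3-(trimethylsilyl)phenyllithium | CCN(CC)C(=O)Oc1c([Li])c(OC)cc(OCOC)c1[Si](C)(C)C | intermediate (not isolated)
8 | 2-(diethylcarbamoyloxy)-6-methoxy-4-(methoxymethoxy)-3-(trimethylsilyl)phenylcopper | CCN(CC)C(=O)Oc1c([Cu])c(OC)cc(OCOC)c1[Si](C)(C)C | intermediate (not isolated)
9 | 3-methoxy-5-(methoxymethoxy)-2-(3-methylbut-2-enyl)-6-(trimethylsilyl)phenyl N,N-diethylcarbamate | CCN(CC)C(=O)Oc1c(CC=C(C)C)c(OC)cc(OCOC)c1[Si](C)(C)C | intermediate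
10 | 3-methoxy-5-(methoxymethoxy)-2-(3-methylbut-2-enyl)-6-(trimethylsilyl)phenol | COc1cc(OCOC)c([Si](C)(C)C)c(O)c1CC=C(C)C | intermediate
11 | 3-methoxy-5-(methoxymethoxy)-2-(3-methylbut-2-enyl)-6-(trimethylsilyl)phenyl trifluoromethanesulfonate | COc1cc(OCOC)c([Si](C)(C)C)c(OS(=O)(=O)C(F)(F)F)c1CC=C(C)C | intermediate
12 | resorcinol | Oc1cccc(O)c1 | starting material
13 | 3-methylbut-2-enal | CC(C)=CC=O | starting material
14 | 3-hydroxy-6-(3-methylbut-2-enylidene)cyclohexa-2,4-dien-1-one (ortho-quinone methide) | O=C1C=C(O)C=CC1=CC=C(C)C | intermediate (not isolated)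
15 | 2,2-dimethyl-2H-chromen-7-ol | CC1(C)C=Cc2ccc(O)cc2O1 | intermediate
16 | 7-hydroxy-2,2-dimethyl-2H-chromene-6-carbaldehyde | CC1(C)C=Cc2cc(C=O)c(O)cc2O1 | intermediate
17 | 7-(methoxymethoxy)-2,2-dimethyl-2H-chromene-6-carbaldehyde | COCOc1cc2OC(C)(C)C=Cc2cc1C=O | intermediate
18 | ethyl acetate | CCOC(C)=O | starting material
19 | lithium 1-ethoxyethenolate | [Li]OC(=C)OCC | intermediate (not isolated)
20 | ethyl 3-hydroxy-3-[7-(methoxymethoxy)-2,2-dimethyl-2H-chromen-6-yl]propanoate (racemic) | CCOC(=O)CC(O)c1cc2c(cc1OCOC)OC(C)(C)C=C2 | intermediate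
21 | ethyl 3-[7-(methoxymethoxy)-2,2-dimethyl-2H-chromen-6-yl]-3-oxopropanoate | CCOC(=O)CC(=O)c1cc2c(cc1OCOC)OC(C)(C)C=C2 | intermediate
22 | ethyl (3R)-3-hydroxy-3-[7-(methoxymethoxy)-2,2-dimethyl-2H-chromen-6-yl]propanoate | CCOC(=O)C[C@@H](O)c1cc2c(cc1OCOC)OC(C)(C)C=C2 | intermediate
23 | ethyl (3R)-3-(tert-butyldimethylsilyloxy)-3-[7-(methoxymethoxy)-2,2-dimethyl-2H-chromen-6-yl]propanoate | CCOC(=O)C[C@@H](O[Si](C)(C)C(C)(C)C)c1cc2c(cc1OCOC)OC(C)(C)C=C2 | intermediate
24 | (3R)-3-(tert-butyldimethylsilyloxy)-3-[7-(methoxymethoxy)-2,2-dimethyl-2H-chromen-6-yl]propanoic acid | CC(C)(C)[Si](C)(C)O[C@@H](c1cc2c(cc1OCOC)OC(C)(C)C=C2)CC(=O)O | intermediate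
25 | cesium (3R)-3-(tert-butyldimethylsilyloxy)-3-[7-(methoxymethoxy)-2,2-dimethyl-2H-chromen-6-yl]propanoate | CC(C)(C)[Si](C)(C)O[C@@H](c1cc2c(cc1OCOC)OC(C)(C)C=C2)CC(=O)[O-].[Cs+] | intermediate (not isolated)
26 | 3,4-didehydro-1-methoxy-5-(methoxymethoxy)-2-(3-methylbut-2-enyl)benzene (ring A aryne) | COC1=C(CC=C(C)C)C#CC(OCOC)=C1 | intermediate (not isolated)
27 | 2-cesio-5-methoxy-3-(methoxymethoxy)-6-(3-methylbut-2-enyl)phenyl (3R)-3-(tert-butyldimethylsilyloxy)-3-[7-(methoxymethoxy)-2,2-dimethyl-2H-chromen-6-yl]propanoate | COc1cc(OCOC)c([Cs])c(OC(=O)C[C@@H](O[Si](C)(C)C(C)(C)C)c2cc3c(cc2OCOC)OC(C)(C)C=C3)c1CC=C(C)C | intermediate (not isolated)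
28 | (3R)-3-(tert-butyldimethylsilyloxy)-1-[2-hydroxy-4-methoxy-6-(methoxymethoxy)-3-(3-methylbut-2-enyl)phenyl]-3-[7-(methoxymethoxy)-2,2-dimethyl-2H-chromen-6-yl]propan-1-one | COc1cc(OCOC)c(C(=O)C[C@@H](O[Si](C)(C)C(C)(C)C)c2cc3c(cc2OCOC)OC(C)(C)C=C3)c(O)c1CC=C(C)C | intermediate
29 | (3R)-3-hydroxy-1-[2-hydroxy-4-methoxy-6-(methoxymethoxy)-3-(3-methylbut-2-enyl)phenyl]-3-[7-(methoxymethoxy)-2,2-dimethyl-2H-chromen-6-yl]propan-1-one | COc1cc(OCOC)c(C(=O)C[C@@H](O)c2cc3c(cc2OCOC)OC(C)(C)C=C3)c(O)c1CC=C(C)C | intermediate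
30 | alkoxytriphenylphosphonium phenoxide of 29 | COc1cc(OCOC)c(C(=O)C[C@@H](O[P+](c2ccccc2)(c2ccccc2)c2ccccc2)c2cc3c(cc2OCOC)OC(C)(C)C=C3)c([O-])c1CC=C(C)C | intermediate (not isolated)
31 | (2S)-7-methoxy-5-(methoxymethoxy)-2-[7-(methoxymethoxy)-2,2-dimethyl-2H-chromen-6-yl]-8-(3-methylbut-2-enyl)-2,3-dihydro-4H-chromen-4-one | COc1cc(OCOC)c2c(c1CC=C(C)C)O[C@H](c1cc3c(cc1OCOC)OC(C)(C)C=C3)CC2=O | intermediate
32 | maackiaflavanone A | COc1cc(O)c2c(c1CC=C(C)C)O[C@H](c1cc3c(cc1O)OC(C)(C)C=C3)CC2=O | target

**Step count.** Total: 18 steps. Longest linear sequence: 12 steps (steps 7–14, then 15–18); the ring A branch (steps 1–6) joins at step 15.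

**Steps most likely to fail**

1. Step 15 (aryne oxy-acylation). What may go wrong: the aryl anion is protonated (by adventitious water or by the α-methylene of its own ester) before it attacks the ester, so the sequence stops at the aryl ester; fluoride at the temperature needed strips the silyl ether or triggers β-elimination across C2–C3; the carboxylate adds at C4a in place of C8a. Fallback, aryne-free and by directed metalation: it sets out from carbamate 9 and ester 23 and comes back at ketone 28. Bu4NF in THF removes the trimethylsilyl group of 9 to give 3-methoxy-5-(methoxymethoxy)-2-(3-methylbut-2-enyl)phenyl N,N-diethylcarbamate F1. iBu2AlH at −78 °C reduces 23 to (3R)-3-(tert-butyldimethylsilyloxy)-3-[7-(methoxymethoxy)-2,2-dimethyl-2H-chromen-6-yl]propanal F2. F1 is lithiated with s-BuLi/TMEDA at −78 °C, now at the freed position between carbamate and OMOM (C4a); kinetic conditions are kept to avoid deprotonation of the prenyl methylene. After transmetalation with CeCl3 to suppress enolisation, the aryl metal adds to F2 and gives the carbinol 2-[(3R)-3-(tert-butyldimethylsilyloxy)-1-hydroxy-3-[7-(methoxymethoxy)-2,2-dimethyl-2H-chromen-6-yl]propyl]-5-methoxy-3-(methoxymethoxy)-6-(3-methylbut-2-enyl)phenyl N,N-diethylcarbamate F3, a mixture of epimers at the centre that is oxidised later. LiAlH4 removes the carbamoyl group (from either oxygen, should it have migrated) to give (3R)-3-(tert-butyldimethylsilyloxy)-1-[2-hydroxy-4-methoxy-6-(methoxymethoxy)-3-(3-methylbut-2-enyl)phenyl]-3-[7-(methoxymethoxy)-2,2-dimethyl-2H-chromen-6-yl]propan-1-ol F4, and MnO2 in CH2Cl2 oxidises the ortho-hydroxybenzylic alcohol to 28.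

2. Step 17 (Mitsunobu closure). What may go wrong: the activated benzylic centre, stabilised by the ortho and para oxygens of ring B, ionises, or the β-hydroxy ketone dehydrates and re-closes, so that inversion is incomplete and enantiopurity erodes. Fallback, giving up the stereochemical relay and resolving at the flavanone stage: it sets out from 29 and comes back at 31. NaOAc in refluxing EtOH converts 29 by elimination into the chalcone (E)-1-[2-hydroxy-4-methoxy-6-(methoxymethoxy)-3-(3-methylbut-2-enyl)phenyl]-3-[7-(methoxymethoxy)-2,2-dimethyl-2H-chromen-6-yl]prop-2-en-1-one F5, which closes by oxa-Michael addition to the racemic flavanone 7-methoxy-5-(methoxymethoxy)-2-[7-(methoxymethoxy)-2,2-dimethyl-2H-chromen-6-yl]-8-(3-methylbut-2-enyl)-2,3-dihydro-4H-chromen-4-one F6. Kinetic resolution of F6 by asymmetric transfer hydrogenation (RuCl[(R,R)-TsDPEN](p-cymene), HCO2H/Et3N, stopped near half conversion) should reduce the (2R)-enantiomer to the cis-alcohol (2R,4R)-7-methoxy-5-(methoxymethoxy)-2-[7-(methoxymethoxy)-2,2-dimethyl-2H-chromen-6-yl]-8-(3-methylbut-2-enyl)chroman-4-ol F7 and leave (2S)-flavanone 31, separable by chromatography. The catalyst antipode follows the usual aryl-ketone model and would be confirmed on the first run.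

3. Step 7 (chromene annulation). What may go wrong: C-alkylation at C2 of resorcinol and a second annulation on the product compete, which lowers the amount of the 7-hydroxy isomer. Fallback, by Friedel–Crafts acylation and oxa-Michael closure: it sets out from resorcinol 12 and comes back at chromenol 15. 12 and 3-methylbut-2-enoic acid (CC(C)=CC(=O)O) in P2O5/MeSO3H at 70 °C give 7-hydroxy-2,2-dimethylchroman-4-one F8 (acylation para to one hydroxyl, ring closure by the other). NaBH4 in MeOH reduces it to 2,2-dimethylchromane-4,7-diol F9, and catalytic TsOH in warm toluene dehydrates the para-hydroxybenzylic alcohol to 15.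

**Further compounds**

F1 | step 15 | 3-methoxy-5-(methoxymethoxy)-2-(3-methylbut-2-enyl)phenyl N,N-diethylcarbamate | CCN(CC)C(=O)Oc1cc(OCOC)cc(OC)c1CC=C(C)C
F2 | step 15 | (3R)-3-(tert-butyldimethylsilyloxy)-3-[7-(methoxymethoxy)-2,2-dimethyl-2H-chromen-6-yl]propanal | O=CC[C@@H](O[Si](C)(C)C(C)(C)C)c1cc2c(cc1OCOC)OC(C)(C)C=C2
F3 | step 15 | 2-[(3R)-3-(tert-butyldimethylsilyloxy)-1-hydroxy-3-[7-(methoxymethoxy)-2,2-dimethyl-2H-chromen-6-yl]propyl]-5-methoxy-3-(methoxymethoxy)-6-(3-methylbut-2-enyl)phenyl N,N-diethylcarbamate | CCN(CC)C(=O)Oc1c(CC=C(C)C)c(OC)cc(OCOC)c1C(O)C[C@@H](O[Si](C)(C)C(C)(C)C)c1cc2c(cc1OCOC)OC(C)(C)C=C2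
F4 | step 15 | (3R)-3-(tert-butyldimethylsilyloxy)-1-[2-hydroxy-4-methoxy-6-(methoxymethoxy)-3-(3-methylbut-2-enyl)phenyl]-3-[7-(methoxymethoxy)-2,2-dimethyl-2H-chromen-6-yl]propan-1-ol | COc1cc(OCOC)c(C(O)C[C@@H](O[Si](C)(C)C(C)(C)C)c2cc3c(cc2OCOC)OC(C)(C)C=C3)c(O)c1CC=C(C)C
F5 | step 17 | (E)-1-[2-hydroxy-4-methoxy-6-(methoxymethoxy)-3-(3-methylbut-2-enyl)phenyl]-3-[7-(methoxymethoxy)-2,2-dimethyl-2H-chromen-6-yl]prop-2-en-1-one | COc1cc(OCOC)c(C(=O)/C=C/c2cc3c(cc2OCOC)OC(C)(C)C=C3)c(O)c1CC=C(C)C
F6 | step 17 | racemic 7-methoxy-5-(methoxymethoxy)-2-[7-(methoxymethoxy)-2,2-dimethyl-2H-chromen-6-yl]-8-(3-methylbut-2-enyl)-2,3-dihydro-4H-chromen-4-one | COc1cc(OCOC)c2c(c1CC=C(C)C)OC(c1cc3c(cc1OCOC)OC(C)(C)C=C3)CC2=O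
F7 | step 17 | (2R,4R)-7-methoxy-5-(methoxymethoxy)-2-[7-(methoxymethoxy)-2,2-dimethyl-2H-chromen-6-yl]-8-(3-methylbut-2-enyl)chroman-4-ol | COc1cc(OCOC)c2c(c1CC=C(C)C)O[C@@H](c1cc3c(cc1OCOC)OC(C)(C)C=C3)C[C@H]2O
F8 | step 7 | 7-hydroxy-2,2-dimethylchroman-4-one | CC1(C)CC(=O)c2ccc(O)cc2O1
F9 | step 7 | 2,2-dimethylchromane-4,7-diol (racemic) | CC1(C)CC(O)c2ccc(O)cc2O1
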